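## Structural features

The target joins two units through one ketone carbonyl: C7 of a 6-hydroxy-4-methoxy-1-benzofuran (the acylated carbon lies between C7a, which carries the furan oxygen, and the phenolic C6) and C1 of a cyclohexene. The carbocycle has its double bond between C3 (methyl) and C4 and three contiguous stereocentres, C6 (phenyl), C1 (acyl) and C2 (3-methylbut-2-en-1-yl, "prenyl"), of configuration 1R,2S,6R. The acyl group is trans to phenyl and cis to prenyl, so prenyl and phenyl lie on opposite faces. C1 is α to the ketone and can epimerise; C2 is allylic and, because of the neighbouring C3 methyl, holds its prenyl group pseudoaxial, so the equatorial-acyl arrangement of the target is not clearly the more stable one at C1. Sensitive groups are the two trisubstituted alkenes (protic and Lewis acids, halogens, electrophilic oxidants), the electron-rich benzofuran with its acidic C2–H, and the chelated phenol. The real difficulties are the C6/C1/C2 triad with the enolisable centre in the middle, a ring double bond that must sit at C3=C4 only, and an arene acylated between two oxygens. The key step exploits three features: C6–C5 is a PhCH–CH2 pair (the two carbons of β-nitrostyrene), C1 is the α-carbon of a carbonyl group, and C4 lies next to methyl-bearing C3 and can be the carbonyl carbon of an α-methyl aldehyde. The six-membered ring is then closed by C1–C6 and C5–C4, with a nitro group on C5 as removable activator.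

## Logic of the disconnections

32 is traced to 31 by cutting the O–CH2 bond of an acetal-type ether on the C6 phenol. The phenol must be masked during organolithium chemistry, and the same group stabilises the lithio species. The demand is a final cleavage mild enough for two trisubstituted alkenes; this is met because the ether sits ortho to the carbonyl.

31 is traced through 30 to 19 and 29 by cutting the bond between the carbonyl carbon and aryl C7. This is the only bond joining the two halves, and the carbonyl carbon stays on the carbocycle as an aldehyde so that C1 never passes through an activated acyl derivative. The gain is two fragments of similar size. The demand is a metal at C7 although furan C2–H is the most acidic site, hence bromine–lithium exchange on 28, and an oxidation that does not epimerise C1.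

28 is traced through 27 and 26 to 24 and 25, and 24 through 23 and 21 to 20. The cuts are the furan C3–C3a bond and the ether O–CH2 bond, and before that the C–Br bond at the carbon between the two oxygens. That bromine blocks the wrong ortho position, so 26 can only cyclise next to the methoxy group, and it is later the handle for lithiation. The gain is the symmetric, commercial 20. The demands are a statistical monoalkylation of 24 and an acid cyclisation that keeps the bromine.

19 is traced to 17 by cutting the C1–H bond. The Michael step cannot give the required C1 configuration directly: the syn adduct of an aldehyde and a nitroalkene, closed into a ring through the α-substituent and not through the formyl carbon, has formyl cis to the aryl group. Equilibration is not a safe remedy, because prenyl is axial or pseudoaxial throughout and the two C1 epimers are expected to be close in energy. C1 is therefore set by kinetic protonation of enolate 18, which demands that the pseudoaxial prenyl group screens one face of C1.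

17 is traced through 16 and 15 to 13 by exchanging C4–H for C4–OTf and the C3=C4 alkene for a C4 ketone. The alkene position is then decided by the more substituted enolate 14. The demand is thermodynamic enolisation toward C3 and not C5.

13 is traced through 12 and 11 to 10 by restoring the C5–NO2 bond, the C4 hydroxyl and the free aldehyde. Radical denitration needs the adjacent carbonyl, so the alcohol is oxidised first. The aldehyde is masked because steps 8 and 9 would otherwise attack it.

10 is traced to 7 and 8 by cutting C1–C6 and C4–C5 (via 9). This removes the ring and two stereocentres at once and leaves a commercial acceptor and an acyclic dialdehyde with a single fixed stereocentre. The demands are enamine formation at the unbranched arm only, and catalyst control at C6 against the preset C2 centre.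

7 is traced through 6 to 4 and 5 by recognising a 1,5-dialdehyde as a hydrolysed 2-alkoxy-3,4-dihydro-2H-pyran and cutting O1–C2 and C3–C4 of 6. One catalytic cycloaddition sets the future C2 and delivers both aldehydes in masked form. This replaces a route through a desymmetrised 3-prenylglutaric anhydride, whose preparation passes through a deconjugation-prone β,γ-unsaturated aldehyde condensation and a hot decarboxylation, and needs about four more steps. The demand is facial selectivity on the oxadiene and a pure E geometry in 4.

4 is traced to 1 and 2 by cutting the C2=C3 double bond (via 3). The demand is that 3 is never isolated or exposed to base.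

## Other disconnections considered

Alternative 1: The cut is C1–C2 of the carbocycle, with C4 reconnected to an ester oxygen. This leads from the acid A1, (1R,2S,6R)-3-methyl-2-(3-methylbut-2-en-1-yl)-6-phenylcyclohex-3-ene-1-carboxylic acid, back to the cis-lactone A2, (4R,6R)-4-phenyl-6-[(2E)-6-methylhepta-2,5-dien-2-yl]oxan-2-one.
- Forward step: A2 is O-silylated (LiN(SiMe3)2, t-BuMe2SiCl) to the cyclic ketene acetal A3. On warming, A3 undergoes the [3,3] shift through a boat array enforced by the two-carbon tether, forming C1–C2, breaking C4–O and giving A1 after hydrolysis of the silyl ester.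
- In its favour: the alkene is born at C3=C4 with no regiochemical question. C1 and C2 arise together and stereospecifically: the cis-lactone places carboxyl trans to phenyl, and the E-alkene places prenyl cis to carboxyl. No nitro group or oxygen has to be removed.
- Against it: A2 holds two stereocentres and an E-trisubstituted alkene inside a skipped diene, and any Z isomer gives the C2 epimer. Its enantioselective preparation is expected to be clearly longer than that of 7. A1 must then be turned into a hindered aryl ketone through an activated acyl derivative, which exposes C1 to epimerisation through a ketene.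
- Comparison: on structure and mechanism it is the better plan at C1, which it sets directly, where the chosen plan has to reset C1 in step 11. It is also better on alkene placement, and after the key step (about three steps against ten). It is worse before the key step, so the totals are expected to be similar. The chosen plan is preferred for its three-step precursor and for the more reliable aldehyde addition. Alternative 1 would become the plan of choice if step 11 failed.

Alternative 2: The cuts are C1–C6 and C2=C3, after moving the target alkene back into an enone. The precursors are the aryl β-diketone A5, 1-[4-methoxy-6-(methoxymethoxy)-1-benzofuran-7-yl]-6-methylhept-5-ene-1,3-dione, and the enone A6, (E)-1-phenylpent-1-en-3-one.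
- Forward step: under a cinchona primary amine and acid, A5 adds through C1 to the iminium ion of A6. The ethyl ketone carbon then condenses on the C2 carbonyl to give the cyclohexenone A4. Condensation of A4 with an arenesulfonylhydrazide and hydride reduction would then release sulfinate and dinitrogen, with 1,3-transposition of the double bond to C3=C4 and delivery of hydrogen to C2.
- In its favour: it is the most convergent plan. The aryl ketone is present from the start, no nitro group is carried, and the transposition fixes the alkene position by mechanism.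
- Against it: A5 contains a β,γ-unsaturated ketone that can slip into conjugation, and two aldol closures compete. In A4, C1 is α to the aroyl group and γ to the enone, so it is labile and the double bond can move toward the aroyl group. C2 is created only in the last transposition, and its face depends on the direction of hydride attack on a hindered C=N bond.
- Comparison: it uses the same Michael logic for C1–C6 as the chosen plan. It is equal or better on step economy and better on alkene placement than the enol triflate of step 8. It is worse on C2, which in the chosen plan is set in step 2 and never touched again. C1 needs late adjustment in both. The chosen plan is preferred for stereochemical security.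

Alternative 3: The cut is the benzofuran C4–C5 bond, so the benzene ring is built last. The 4-O-demethyl compound A7 is traced to the furan tricarbonyl precursor A8, methyl 2-{1-[(1R,2S,6R)-3-methyl-2-(3-methylbut-2-en-1-yl)-6-phenylcyclohex-3-ene-1-carbonyl]-2-oxopropyl}furan-3-carboxylate.
- Forward step: the dianion of A8 (LiN(SiMe3)2) attacks the furan ester through its terminal methyl carbon in a Claisen-type condensation, and the new ring aromatises to the 4,6-diol A7. Methylation of the non-chelated 4-hydroxyl would finish the synthesis.
- In its favour: the arene substitution pattern is fixed by construction. No aryl halide, no phenol protecting group and no regiochemical question in a furan annulation arise.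
- Against it: it does not address the carbocycle, since A8 already needs the complete (1R,2S,6R) acyl unit. In A8, C1 is α to a β-diketone carbonyl and meets two equivalents of strong base. Making A8 requires C-acylation of a furyl ketone enolate by a hindered acyl donor, and the ester on an electron-rich furan is a weak electrophile.
- Comparison: for the aromatic part it is the better plan on step economy (about five steps against nine) and on regiochemistry. For the carbocycle it is neither better nor worse, because it does not touch it. It is worse on mechanistic certainty and on the safety of C1. It could be grafted onto the chosen route at 19 and is kept as an end-game variant.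

Key step: step 4

**Remarks before the steps**

- Convention: locants C1–C6 of the carbocycle follow the target in all intermediates (C1 carbonyl-bearing, C2 prenyl, C3 methyl, C6 phenyl); prenyl = 3-methylbut-2-en-1-yl. The C2 descriptor changes from R to S at step 6 only because the CIP ranking of its neighbours changes.
- Assumption: the (1S,2R) enantiomer of the chromium catalyst of step 2 is taken to deliver (4S)-6; the facial sense is confirmed on the first run and the (1R,2S) complex is used if it proves to be the reverse.

## Route

Step 1
Reactants: 1 4-methylpent-3-en-1-ol; 2 2-(triphenyl-λ5-phosphanylidene)propanal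
Product: 4 (2E)-2,6-dimethylhepta-2,5-dienal, via 4-methylpent-3-enal 3 (not isolated)
Conditions: DMP, NaHCO3, CH2Cl2, 0 °C to rt; then 2, rt to 40 °C
Reagents that add atoms: none
Why: Buffered periodinane oxidation gives the β,γ-unsaturated aldehyde without moving the double bond, and Wittig olefination in the same flask with the stabilised formyl ylide consumes it before it can isomerise; stabilised ylides give the E enal.

Step 2
Reactants: 4 (2E)-2,6-dimethylhepta-2,5-dienal; 5 ethoxyethene
Product: 6 (2S,4S)-2-ethoxy-5-methyl-4-(3-methylbut-2-en-1-yl)-3,4-dihydro-2H-pyran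
Conditions: 5 (10 equiv, neat), CrCl(L) 5 mol % (trivalent chromium; L = (1S,2R)-1-{[3-(1-adamantyl)-5-methyl-2-oxidobenzylidene]amino}indan-2-olate), 4 Å MS, rt
Reagents that add atoms: none
Why: Inverse-electron-demand hetero-Diels–Alder reaction of the enal as 1-oxadiene with the vinyl ether under a chiral Lewis acid; endo approach gives the cis-2,4 adduct and the catalyst-selected face sets C4 (the future C2 of the carbocycle), while the isolated prenyl alkene is not a partner.

Step 3
Reactants: 6 (2S,4S)-2-ethoxy-5-methyl-4-(3-methylbut-2-en-1-yl)-3,4-dihydro-2H-pyran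
Product: 7 (3S)-2-methyl-3-(3-methylbut-2-en-1-yl)pentanedial (C2 epimers)
Conditions: 0.5 M HCl (aq), THF, 0 °C to rt; used crude
Reagents that add atoms: water, O
Why: Acid hydrolysis of the cyclic acetal and enol ether unmasks both aldehydes; the stereocentre that carries prenyl is not touched, and the α-methyl centre forms as a mixture that is erased in steps 8 and 9.

Step 4
Reactants: 7 (3S)-2-methyl-3-(3-methylbut-2-en-1-yl)pentanedial; 8 [(E)-2-nitroethenyl]benzene
Product: 10 (2R,6R)-4-hydroxy-3-methyl-2-(3-methylbut-2-en-1-yl)-5-nitro-6-phenylcyclohexane-1-carbaldehyde (C1 formed as S, formyl cis to phenyl; C3, C4, C5 not assigned), via Michael adduct 9 (not isolated)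
Conditions: (R)-2-[diphenyl(trimethylsilyloxy)methyl]pyrrolidine (20 mol %), THF, rt
Reagents that add atoms: none
Why: The secondary amine condenses only with the unbranched CH2–CHO arm of 7, and the E enamine, one face of which is screened by the CPh2OSiMe3 group, adds through its β-carbon to the β-carbon of 8 in the acyclic synclinal arrangement, forming C1–C6 and giving 9 after hydrolysis of the iminium ion. The nitro-bearing carbon of 9 then attacks the remaining α-methyl aldehyde in a 6-exo-trig Henry closure (C5–C4), promoted by the amine. The closest known reaction type is the diarylprolinol silyl ether catalysed domino Michael–Henry reaction of pentane-1,5-dial with nitroalkenes to nitrocyclohexanols. C6 is controlled by the catalyst: the R catalyst gives the R configuration at the phenyl-bearing carbon, trans to the prenyl group preset at C2, and is expected to override the weak bias of that remote centre. C1 is also set by the catalyst, but as the syn adduct; since the ring closes through the α-substituent and not through the formyl carbon, syn means formyl cis to phenyl (1S), and because prenyl is axial in the product chair the C1 equilibrium cannot be trusted, so C1 is left to step 11. C4 and C5 arise under the reversible Henry and nitronate equilibria and C3 from the epimeric α-methyl centre of 7; all three are destroyed in steps 6 to 9. The step needs site selectivity between the two aldehydes, secured by the α-methyl branch, and facial selectivity at C6, secured by the catalyst.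

Step 5
Reactants: 10 (2R,6R)-4-hydroxy-3-methyl-2-(3-methylbut-2-en-1-yl)-5-nitro-6-phenylcyclohexane-1-carbaldehyde
Product: 11 (2R,6R)-1-(dimethoxymethyl)-3-methyl-2-(3-methylbut-2-en-1-yl)-5-nitro-6-phenylcyclohexan-4-ol
Conditions: HC(OMe)3, PPTS (cat.), MeOH, rt
Reagents that add atoms: trimethyl orthoformate, COC(OC)OC
Why: Acid-catalysed acetalisation with the orthoformate as water scavenger shields the aldehyde from the enolate and hydride chemistry of steps 8 and 9; methanol traps the oxocarbenium ion faster than the prenyl alkene can, and the nitro alcohol tolerates the weak acid.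

Step 6
Reactants: 11 (2R,6R)-1-(dimethoxymethyl)-3-methyl-2-(3-methylbut-2-en-1-yl)-5-nitro-6-phenylcyclohexan-4-ol
Product: 12 (2S,6R)-1-(dimethoxymethyl)-3-methyl-2-(3-methylbut-2-en-1-yl)-5-nitro-6-phenylcyclohexan-4-one
Conditions: DMP, CH2Cl2, 0 °C to rt; neutral work-up
Reagents that add atoms: none
Why: Periodinane oxidation of a secondary β-nitro alcohol to the α-nitro ketone is an established oxidation; base is avoided because α-nitro ketones are acidic and open by retro-Claisen cleavage.

Step 7
Reactants: 12 (2S,6R)-1-(dimethoxymethyl)-3-methyl-2-(3-methylbut-2-en-1-yl)-5-nitro-6-phenylcyclohexan-4-one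
Product: 13 (2S,6R)-1-(dimethoxymethyl)-3-methyl-2-(3-methylbut-2-en-1-yl)-6-phenylcyclohexan-4-one
Conditions: Bu3SnH, AIBN (cat.), toluene, 80 °C
Reagents that add atoms: none
Why: Radical denitration of an α-nitro ketone: the stannyl radical adds to a nitro oxygen, fragmentation gives the carbonyl-stabilised C5 radical, and hydrogen transfer from Bu3SnH at normal concentration outruns any cyclisation onto the prenyl alkene; C6 is not affected.

Step 8
Reactants: 13 (2S,6R)-1-(dimethoxymethyl)-3-methyl-2-(3-methylbut-2-en-1-yl)-6-phenylcyclohexan-4-one
Product: 15 (2S,6R)-1-(dimethoxymethyl)-3-methyl-2-(3-methylbut-2-en-1-yl)-6-phenylcyclohex-3-en-4-yl trifluoromethanesulfonate, via bromomagnesium enolate 14 (not isolated)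
Conditions: i-Pr2NMgBr, THF, 0 °C to rt; then PhNTf2, rt
Reagents that add atoms: N-phenylbis(trifluoromethanesulfonimide), O=S(=O)(N(c1ccccc1)S(=O)(=O)C(F)(F)F)C(F)(F)F
Why: The magnesium amide equilibrates the enolates to the more substituted C3=C4 enolate (thermodynamic enolisation), which is O-sulfonylated; C2 and C6 carry no acidic hydrogen and the acetal keeps C1 out of play.

Step 9
Reactants: 15 (2S,6R)-1-(dimethoxymethyl)-3-methyl-2-(3-methylbut-2-en-1-yl)-6-phenylcyclohex-3-en-4-yl trifluoromethanesulfonate
Product: 16 (2S,6R)-1-(dimethoxymethyl)-3-methyl-2-(3-methylbut-2-en-1-yl)-6-phenylcyclohex-3-ene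
Conditions: Pd(OAc)2, PPh3, n-Bu3N, HCO2H, DMF, 60 °C
Reagents that add atoms: none
Why: Palladium-catalysed formate reduction of the enol triflate (oxidative addition, formate exchange, loss of CO2, C–H reductive elimination) puts hydrogen on C4 and leaves the double bond where the enolate fixed it.

Step 10
Reactants: 16 (2S,6R)-1-(dimethoxymethyl)-3-methyl-2-(3-methylbut-2-en-1-yl)-6-phenylcyclohex-3-ene
Product: 17 (2S,6R)-3-methyl-2-(3-methylbut-2-en-1-yl)-6-phenylcyclohex-3-ene-1-carbaldehyde (C1 epimers, mainly 1S)
Conditions: oxalic acid, THF–H2O, rt
Reagents that add atoms: water, O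
Why: Aqueous acid hydrolysis of the dimethyl acetal; water captures the oxocarbenium ion before the neighbouring prenyl alkene can add to it, which is why no anhydrous Lewis acid is used here.

Step 11
Reactants: 17 (2S,6R)-3-methyl-2-(3-methylbut-2-en-1-yl)-6-phenylcyclohex-3-ene-1-carbaldehyde
Product: 19 (1R,2S,6R)-3-methyl-2-(3-methylbut-2-en-1-yl)-6-phenylcyclohex-3-ene-1-carbaldehyde, via potassium enolate 18 (not isolated)
Conditions: KN(SiMe3)2, THF, −78 °C; then AcOH, −78 °C
Reagents that add atoms: none
Why: Kinetic protonation of an exocyclic enolate: prenyl at C2 is pseudoaxial (it avoids both the C3 methyl and the enolate substituent) and phenyl is equatorial, so the proton enters C1 anti to prenyl, which places formyl cis to prenyl and trans to phenyl (1R).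

Step 12
Reactants: 20 5-methoxybenzene-1,3-diol
Product: 21 1-methoxy-3,5-bis(methoxymethoxy)benzene
Conditions: MOMCl, i-Pr2NEt, CH2Cl2, 0 °C to rt
Reagents that add atoms: chloromethyl methyl ether, COCCl
Why: Williamson-type O-alkylation of both phenols; the two acetal ethers are the directing groups for step 13.

Step 13
Reactants: 21 1-methoxy-3,5-bis(methoxymethoxy)benzene
Product: 23 2-bromo-5-methoxy-1,3-bis(methoxymethoxy)benzene, via aryllithium 22 (not isolated)
Conditions: n-BuLi, THF, 0 °C; then BrCCl2CCl2Br, −78 °C to rt
Reagents that add atoms: 1,2-dibromo-1,1,2,2-tetrachloroethane, ClC(Cl)(Br)C(Cl)(Cl)Br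
Why: Directed ortho-metalation occurs at the carbon flanked by both chelating OCH2OMe groups, in preference to the carbons flanked by one such group and OMe, and the aryllithium is brominated by halogen transfer.

Step 14
Reactants: 23 2-bromo-5-methoxy-1,3-bis(methoxymethoxy)benzene
Product: 24 2-bromo-5-methoxybenzene-1,3-diol
Conditions: 3 M HCl (aq), MeOH, 50 °C
Reagents that add atoms: none
Why: Acid-catalysed acetal exchange with methanol removes both directing groups; the protecting group has to come off here because it would not survive step 16.

Step 15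
Reactants: 24 2-bromo-5-methoxybenzene-1,3-diol (2 equiv, excess recovered); 25 2-bromo-1,1-diethoxyethane
Product: 26 2-bromo-3-(2,2-diethoxyethoxy)-5-methoxyphenol
Conditions: K2CO3, DMF, 90 °C
Reagents that add atoms: none
Why: Williamson ether synthesis on one of two equivalent phenols; the excess of diol limits dialkylation and the unreacted diol is recycled.

Step 16
Reactants: 26 2-bromo-3-(2,2-diethoxyethoxy)-5-methoxyphenol
Product: 27 7-bromo-4-methoxy-1-benzofuran-6-ol
Conditions: Amberlyst-15, PhCl, 110 °C
Reagents that add atoms: none
Why: Acid-catalysed cyclodehydration of an aryloxyacetaldehyde acetal (intramolecular electrophilic substitution, then loss of ethanol); one ortho position is blocked by bromine, so closure can only occur at the carbon next to the methoxy group, which fixes the 4-methoxy-6-hydroxy pattern.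

Step 17
Reactants: 27 7-bromo-4-methoxy-1-benzofuran-6-ol
Product: 28 7-bromo-4-methoxy-6-(methoxymethoxy)-1-benzofuran
Conditions: MOMCl, i-Pr2NEt, CH2Cl2, 0 °C to rt
Reagents that add atoms: chloromethyl methyl ether, COCCl
Why: O-alkylation of the phenol; the acetal ether survives organolithium chemistry, coordinates the neighbouring lithium and is removable under mild acid.

Step 18
Reactants: 28 7-bromo-4-methoxy-6-(methoxymethoxy)-1-benzofuran (1.5 equiv); 19 (1R,2S,6R)-3-methyl-2-(3-methylbut-2-en-1-yl)-6-phenylcyclohex-3-ene-1-carbaldehyde
Product: 30 [4-methoxy-6-(methoxymethoxy)-1-benzofuran-7-yl][(1R,2S,6R)-3-methyl-2-(3-methylbut-2-en-1-yl)-6-phenylcyclohex-3-en-1-yl]methanol (carbinol epimers), via 7-lithiobenzofuran 29 (not isolated)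
Conditions: 28, t-BuLi (2 equiv per Br), Et2O, −78 °C; then 19, −78 to −40 °C
Reagents that add atoms: none
Why: Bromine–lithium exchange at −78 °C is faster than deprotonation of furan C2–H and places lithium at C7 next to the coordinating ether; 1,2-addition to the aldehyde follows, and any enolised aldehyde is reprotonated in the sense of step 11; the carbinol centre is removed in step 19.

Step 19
Reactants: 30 [4-methoxy-6-(methoxymethoxy)-1-benzofuran-7-yl][(1R,2S,6R)-3-methyl-2-(3-methylbut-2-en-1-yl)-6-phenylcyclohex-3-en-1-yl]methanol
Product: 31 [4-methoxy-6-(methoxymethoxy)-1-benzofuran-7-yl][(1R,2S,6R)-3-methyl-2-(3-methylbut-2-en-1-yl)-6-phenylcyclohex-3-en-1-yl]methanone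
Conditions: DMP, NaHCO3, CH2Cl2, rt
Reagents that add atoms: none
Why: Periodinane oxidation of the hindered secondary benzylic alcohol under buffered, non-enolising conditions; C1 is not disturbed.

Step 20
Reactants: 31 [4-methoxy-6-(methoxymethoxy)-1-benzofuran-7-yl][(1R,2S,6R)-3-methyl-2-(3-methylbut-2-en-1-yl)-6-phenylcyclohex-3-en-1-yl]methanone
Product: 32 (6-hydroxy-4-methoxy-1-benzofuran-7-yl)[(1R,2S,6R)-3-methyl-2-(3-methylbut-2-en-1-yl)-6-phenylcyclohex-3-en-1-yl]methanone
Conditions: 2 M HCl (aq), MeOH, rt
Reagents that add atoms: none
Why: Acid methanolysis of the acetal ether, which is especially labile ortho to the carbonyl group; room temperature and dilute acid spare both trisubstituted alkenes and the benzofuran, and the hindered ketone does not enolise.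

## Compound list

1 | 4-methylpent-3-en-1-ol | CC(C)=CCCO | starting material
2 | 2-(triphenyl-λ5-phosphanylidene)propanal | CC(C=O)=P(c1ccccc1)(c1ccccc1)c1ccccc1 | starting material
3 | 4-methylpent-3-enal | CC(C)=CCC=O | intermediate (not isolated)
4 | (2E)-2,6-dimethylhepta-2,5-dienal | CC(C)=CC/C=C(\C)C=O | intermediate
5 | ethoxyethene | C=COCC | starting material
6 | (2S,4S)-2-ethoxy-5-methyl-4-(3-methylbut-2-en-1-yl)-3,4-dihydro-2H-pyran | CCO[C@@H]1C[C@H](CC=C(C)C)C(C)=CO1 | intermediate
7 | (3S)-2-methyl-3-(3-methylbut-2-en-1-yl)pentanedial, C2 epimers | O=CC[C@H](CC=C(C)C)C(C)C=O | intermediate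
8 | [(E)-2-nitroethenyl]benzene | [O-][N+](=O)/C=C/c1ccccc1 | starting material
9 | (3R,4S)-2-methyl-3-(3-methylbut-2-en-1-yl)-4-[(1R)-2-nitro-1-phenylethyl]pentanedial | O=C[C@H]([C@@H](C[N+](=O)[O-])c1ccccc1)[C@H](CC=C(C)C)C(C)C=O | intermediate (not isolated)
10 | (2R,6R)-4-hydroxy-3-methyl-2-(3-methylbut-2-en-1-yl)-5-nitro-6-phenylcyclohexane-1-carbaldehyde, C1 formed as S, C3–C5 not assigned | O=CC1[C@H](CC=C(C)C)C(C)C(O)C([N+](=O)[O-])[C@H]1c1ccccc1 | intermediate
11 | (2R,6R)-1-(dimethoxymethyl)-3-methyl-2-(3-methylbut-2-en-1-yl)-5-nitro-6-phenylcyclohexan-4-ol | COC(OC)C1[C@H](CC=C(C)C)C(C)C(O)C([N+](=O)[O-])[C@H]1c1ccccc1 | intermediate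
12 | (2S,6R)-1-(dimethoxymethyl)-3-methyl-2-(3-methylbut-2-en-1-yl)-5-nitro-6-phenylcyclohexan-4-one | COC(OC)C1[C@H](CC=C(C)C)C(C)C(=O)C([N+](=O)[O-])[C@H]1c1ccccc1 | intermediate
13 | (2S,6R)-1-(dimethoxymethyl)-3-methyl-2-(3-methylbut-2-en-1-yl)-6-phenylcyclohexan-4-one | COC(OC)C1[C@H](CC=C(C)C)C(C)C(=O)C[C@H]1c1ccccc1 | intermediate
14 | bromomagnesium (2S,6R)-1-(dimethoxymethyl)-3-methyl-2-(3-methylbut-2-en-1-yl)-6-phenylcyclohex-3-en-4-olate | COC(OC)C1[C@H](CC=C(C)C)C(C)=C(O[Mg]Br)C[C@H]1c1ccccc1 | intermediate (not isolated)
15 | (2S,6R)-1-(dimethoxymethyl)-3-methyl-2-(3-methylbut-2-en-1-yl)-6-phenylcyclohex-3-en-4-yl trifluoromethanesulfonate | COC(OC)C1[C@H](CC=C(C)C)C(C)=C(OS(=O)(=O)C(F)(F)F)C[C@H]1c1ccccc1 | intermediate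
16 | (2S,6R)-1-(dimethoxymethyl)-3-methyl-2-(3-methylbut-2-en-1-yl)-6-phenylcyclohex-3-ene | COC(OC)C1[C@H](CC=C(C)C)C(C)=CC[C@H]1c1ccccc1 | intermediate
17 | (2S,6R)-3-methyl-2-(3-methylbut-2-en-1-yl)-6-phenylcyclohex-3-ene-1-carbaldehyde, C1 epimers | O=CC1[C@H](CC=C(C)C)C(C)=CC[C@H]1c1ccccc1 | intermediate
18 | potassium enolate of 17 (C1 trigonal; C2, C6 as in 17) | [K]OC=C1[C@H](CC=C(C)C)C(C)=CC[C@H]1c1ccccc1 | intermediate (not isolated)
19 | (1R,2S,6R)-3-methyl-2-(3-methylbut-2-en-1-yl)-6-phenylcyclohex-3-ene-1-carbaldehyde | O=C[C@@H]1[C@H](CC=C(C)C)C(C)=CC[C@H]1c1ccccc1 | intermediate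
20 | 5-methoxybenzene-1,3-diol | COc1cc(O)cc(O)c1 | starting material
21 | 1-methoxy-3,5-bis(methoxymethoxy)benzene | COCOc1cc(OC)cc(OCOC)c1 | intermediate
22 | [4-methoxy-2,6-bis(methoxymethoxy)phenyl]lithium | [Li]c1c(OCOC)cc(OC)cc1OCOC | intermediate (not isolated)
23 | 2-bromo-5-methoxy-1,3-bis(methoxymethoxy)benzene | COCOc1cc(OC)cc(OCOC)c1Br | intermediate
24 | 2-bromo-5-methoxybenzene-1,3-diol | COc1cc(O)c(Br)c(O)c1 | intermediate
25 | 2-bromo-1,1-diethoxyethane | CCOC(CBr)OCC | starting material
26 | 2-bromo-3-(2,2-diethoxyethoxy)-5-methoxyphenol | CCOC(COc1cc(OC)cc(O)c1Br)OCC | intermediate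
27 | 7-bromo-4-methoxy-1-benzofuran-6-ol | COc1cc(O)c(Br)c2occc12 | intermediate
28 | 7-bromo-4-methoxy-6-(methoxymethoxy)-1-benzofuran | COCOc1cc(OC)c2ccoc2c1Br | intermediate
29 | [4-methoxy-6-(methoxymethoxy)-1-benzofuran-7-yl]lithium | [Li]c1c(OCOC)cc(OC)c2ccoc12 | intermediate (not isolated)
30 | [4-methoxy-6-(methoxymethoxy)-1-benzofuran-7-yl][(1R,2S,6R)-3-methyl-2-(3-methylbut-2-en-1-yl)-6-phenylcyclohex-3-en-1-yl]methanol, carbinol epimers | COCOc1cc(OC)c2ccoc2c1C(O)[C@@H]1[C@H](CC=C(C)C)C(C)=CC[C@H]1c1ccccc1 | intermediate
31 | [4-methoxy-6-(methoxymethoxy)-1-benzofuran-7-yl][(1R,2S,6R)-3-methyl-2-(3-methylbut-2-en-1-yl)-6-phenylcyclohex-3-en-1-yl]methanone | COCOc1cc(OC)c2ccoc2c1C(=O)[C@@H]1[C@H](CC=C(C)C)C(C)=CC[C@H]1c1ccccc1 | intermediate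
32 | (6-hydroxy-4-methoxy-1-benzofuran-7-yl)[(1R,2S,6R)-3-methyl-2-(3-methylbut-2-en-1-yl)-6-phenylcyclohex-3-en-1-yl]methanone | COc1cc(O)c(C(=O)[C@@H]2[C@H](CC=C(C)C)C(C)=CC[C@H]2c2ccccc2)c2occc12 | target

## Step count and least certain steps

Total step count: 20. Longest linear sequence: 14 steps (steps 1 to 11 and 18 to 20, from 1). The aryl branch (steps 12 to 17) joins at step 18.

Step 4 (key step). The most likely failure is insufficient override of the preset C2 centre by the catalyst, which would give poor facial selectivity at C6. The second is a Henry closure that stalls on the α-branched aldehyde, so that 9 accumulates and degrades. The fallback sets out from 9 and returns at 11. The Michael stage alone is run at 0 °C with the same amine and a carboxylic acid co-catalyst, and 9 is isolated. It is converted with Me3SiCl and Et3N into the trimethylsilyl nitronate of 9 F1, which is closed with catalytic Bu4NF at −78 °C to the 4-O-trimethylsilyl ether of 10 F2 (fluoride-triggered silyl nitronate aldol, not reversible under these conditions). Acetalisation of F2 under the conditions of step 5 also removes the silyl ether and gives 11.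

Step 2. The most likely failure is low facial discrimination on an α-methyl, β-alkyl enal, or slow cycloaddition that lets the vinyl ether polymerise. The fallback sets out from 3 and returns at 7, and is about four steps longer.
- 3 is condensed with diethyl malonate (TiCl4, pyridine) to diethyl 2-(4-methylpent-3-en-1-ylidene)propanedioate F3.
- A second diethyl malonate is added (NaOEt cat.) to give tetraethyl 2-(3-methylbut-2-en-1-yl)propane-1,1,3,3-tetracarboxylate F4.
- Saponification (KOH) and decarboxylation in hot pyridine give 3-(3-methylbut-2-en-1-yl)pentanedioic acid F5, and Ac2O closes it to 4-(3-methylbut-2-en-1-yl)oxane-2,6-dione F6.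
- Methanolysis under a cinchona-alkaloid sulfonamide catalyst, with the pseudoenantiomer chosen for the S product, gives (3S)-5-methoxy-3-(3-methylbut-2-en-1-yl)-5-oxopentanoic acid F7.
- The dianion (LiN(i-Pr)2, 2.2 equiv) is methylated with MeI at the ester α-carbon to (3S)-5-methoxy-4-methyl-3-(3-methylbut-2-en-1-yl)-5-oxopentanoic acid F8.
- LiAlH4 gives (3S)-2-methyl-3-(3-methylbut-2-en-1-yl)pentane-1,5-diol F9, and Swern oxidation gives 7.

Step 8. The most likely failure is incomplete regiocontrol of enolisation, with some of the less substituted C4=C5 enolate trapped and the alkene misplaced after step 9. The fallback sets out from 13 and returns at 16. 13 is reduced with Li[BH(s-Bu)3] to the axial alcohol (2R,6R)-1-(dimethoxymethyl)-3-methyl-2-(3-methylbut-2-en-1-yl)-6-phenylcyclohexan-4-ol F10. F10 is dehydrated with the sulfurane Ph2S[OC(CF3)2Ph]2 by anti elimination toward the tertiary C3–H, which gives 16.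

Step 11. The most likely failure is poor facial selectivity in the protonation, for instance if the enolate reacts through a conformer with pseudoaxial phenyl, or partial re-equilibration of C1 during work-up. The fallback sets out from 17 and returns at 19. 17 is equilibrated with DBU in toluene, and 19 is separated by chromatography from its epimer (1S,2S,6R)-3-methyl-2-(3-methylbut-2-en-1-yl)-6-phenylcyclohex-3-ene-1-carbaldehyde F11. F11 is resubmitted to the equilibration; the two epimers are expected to be close in energy, so the loop converges on 19.

Step 16. The most likely failure is acid-induced loss or migration of the bromine on the very electron-rich ring, or intermolecular acetal exchange by the free phenol. The fallback sets out from 24, bypasses steps 15 and 16, and returns at 27. 24 is mono-iodinated with N-iodosuccinimide to 2-bromo-4-iodo-5-methoxybenzene-1,3-diol F12. Coupling of F12 with ethynyltrimethylsilane (PdCl2(PPh3)2, CuI, Et3N, DMF, 60 °C) reacts at the C–I bond only and is followed in the same flask by cyclisation of the o-alkynylphenol to 7-bromo-4-methoxy-2-(trimethylsilyl)-1-benzofuran-6-ol F13. Bu4NF removes the silyl group to give 27.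

Step 18. The most likely failure is proton transfer from furan C2–H to the 7-lithio species, which scrambles the site of metalation, or enolisation of the hindered aldehyde in place of addition. The fallback sets out from 19 and returns at 31, so step 19 is not needed. 19 is oxidised (NaClO2, NaH2PO4, 2-methylbut-2-ene) to (1R,2S,6R)-3-methyl-2-(3-methylbut-2-en-1-yl)-6-phenylcyclohex-3-ene-1-carboxylic acid F14. F14 is converted with 1-chloro-N,N,2-trimethylprop-1-en-1-amine into (1R,2S,6R)-3-methyl-2-(3-methylbut-2-en-1-yl)-6-phenylcyclohex-3-ene-1-carbonyl chloride F15. F15 is coupled under Pd(PPh3)4 with chlorido[4-methoxy-6-(methoxymethoxy)-1-benzofuran-7-yl]zinc F16, made from 29 and ZnCl2, to give 31.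

## Further compounds

F1 | step 4 | trimethylsilyl nitronate of 9 | O=C[C@H]([C@@H](C=[N+]([O-])O[Si](C)(C)C)c1ccccc1)[C@H](CC=C(C)C)C(C)C=O
F2 | step 4 | (2R,6R)-3-methyl-2-(3-methylbut-2-en-1-yl)-5-nitro-6-phenyl-4-(trimethylsilyloxy)cyclohexane-1-carbaldehyde | O=CC1[C@H](CC=C(C)C)C(C)C(O[Si](C)(C)C)C([N+](=O)[O-])[C@H]1c1ccccc1
F3 | step 2 | diethyl 2-(4-methylpent-3-en-1-ylidene)propanedioate | CCOC(=O)C(=CCC=C(C)C)C(=O)OCC
F4 | step 2 | tetraethyl 2-(3-methylbut-2-en-1-yl)propane-1,1,3,3-tetracarboxylate | CCOC(=O)C(C(=O)OCC)C(CC=C(C)C)C(C(=O)OCC)C(=O)OCC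
F5 | step 2 | 3-(3-methylbut-2-en-1-yl)pentanedioic acid | OC(=O)CC(CC=C(C)C)CC(=O)O
F6 | step 2 | 4-(3-methylbut-2-en-1-yl)oxane-2,6-dione | O=C1CC(CC=C(C)C)CC(=O)O1
F7 | step 2 | (3S)-5-methoxy-3-(3-methylbut-2-en-1-yl)-5-oxopentanoic acid | OC(=O)C[C@H](CC=C(C)C)CC(=O)OC
F8 | step 2 | (3S)-5-methoxy-4-methyl-3-(3-methylbut-2-en-1-yl)-5-oxopentanoic acid, C4 epimers | OC(=O)C[C@H](CC=C(C)C)C(C)C(=O)OC
F9 | step 2 | (3S)-2-methyl-3-(3-methylbut-2-en-1-yl)pentane-1,5-diol, C2 epimers | OCC[C@H](CC=C(C)C)C(C)CO
F10 | step 8 | (2R,6R)-1-(dimethoxymethyl)-3-methyl-2-(3-methylbut-2-en-1-yl)-6-phenylcyclohexan-4-ol | COC(OC)C1[C@H](CC=C(C)C)C(C)C(O)C[C@H]1c1ccccc1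
F11 | step 11 | (1S,2S,6R)-3-methyl-2-(3-methylbut-2-en-1-yl)-6-phenylcyclohex-3-ene-1-carbaldehyde | O=C[C@H]1[C@H](CC=C(C)C)C(C)=CC[C@H]1c1ccccc1
F12 | step 16 | 2-bromo-4-iodo-5-methoxybenzene-1,3-diol | COc1cc(O)c(Br)c(O)c1I
F13 | step 16 | 7-bromo-4-methoxy-2-(trimethylsilyl)-1-benzofuran-6-ol | COc1cc(O)c(Br)c2oc(cc12)[Si](C)(C)C
F14 | step 18 | (1R,2S,6R)-3-methyl-2-(3-methylbut-2-en-1-yl)-6-phenylcyclohex-3-ene-1-carboxylic acid | OC(=O)[C@@H]1[C@H](CC=C(C)C)C(C)=CC[C@H]1c1ccccc1
F15 | step 18 | (1R,2S,6R)-3-methyl-2-(3-methylbut-2-en-1-yl)-6-phenylcyclohex-3-ene-1-carbonyl chloride | ClC(=O)[C@@H]1[C@H](CC=C(C)C)C(C)=CC[C@H]1c1ccccc1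
F16 | step 18 | chlorido[4-methoxy-6-(methoxymethoxy)-1-benzofuran-7-yl]zinc | Cl[Zn]c1c(OCOC)cc(OC)c2ccoc12
A1 | alternative 1 | (1R,2S,6R)-3-methyl-2-(3-methylbut-2-en-1-yl)-6-phenylcyclohex-3-ene-1-carboxylic acid | OC(=O)[C@@H]1[C@H](CC=C(C)C)C(C)=CC[C@H]1c1ccccc1
A2 | alternative 1 | (4R,6R)-4-phenyl-6-[(2E)-6-methylhepta-2,5-dien-2-yl]oxan-2-one | O=C1C[C@H](c2ccccc2)C[C@H](/C(C)=C/CC=C(C)C)O1
A3 | alternative 1 | tert-butyldimethylsilyl ketene acetal of A2 | CC(C)(C)[Si](C)(C)OC1=C[C@H](c2ccccc2)C[C@H](/C(C)=C/CC=C(C)C)O1
A4 | alternative 2 | 4-[4-methoxy-6-(methoxymethoxy)-1-benzofuran-7-carbonyl]-2-methyl-3-(3-methylbut-2-en-1-yl)-5-phenylcyclohex-2-en-1-one, aroyl trans to phenyl | COCOc1cc(OC)c2ccoc2c1C(=O)[C@@H]1C(CC=C(C)C)=C(C)C(=O)C[C@H]1c1ccccc1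
A5 | alternative 2 | 1-[4-methoxy-6-(methoxymethoxy)-1-benzofuran-7-yl]-6-methylhept-5-ene-1,3-dione | COCOc1cc(OC)c2ccoc2c1C(=O)CC(=O)CC=C(C)C
A6 | alternative 2 | (E)-1-phenylpent-1-en-3-one | CCC(=O)/C=C/c1ccccc1
A7 | alternative 3 | (4,6-dihydroxy-1-benzofuran-7-yl)[(1R,2S,6R)-3-methyl-2-(3-methylbut-2-en-1-yl)-6-phenylcyclohex-3-en-1-yl]methanone | Oc1cc(O)c(C(=O)[C@@H]2[C@H](CC=C(C)C)C(C)=CC[C@H]2c2ccccc2)c2occc12
A8 | alternative 3 | methyl 2-{1-[(1R,2S,6R)-3-methyl-2-(3-methylbut-2-en-1-yl)-6-phenylcyclohex-3-ene-1-carbonyl]-2-oxopropyl}furan-3-carboxylate | COC(=O)c1ccoc1C(C(C)=O)C(=O)[C@@H]1[C@H](CC=C(C)C)C(C)=CC[C@H]1c1ccccc1
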